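**Strategy.** The dihydrofuran ring is closed at C2–C3 by an enantioselective 1,5 C–H insertion of a donor/donor rhodium carbene. The route exploits that C3a of the benzo ring is flanked by two phenolic oxygens (O1 and the C4 oxygen) and lies para to the styryl carbon C6. The carbene precursor is therefore a locally symmetric diaryl hydrazone whose 4-bromo-2,6-bis(arylmethoxy)phenyl ring carries two identical guaiacyl-type benzyl ethers. Either arm delivers C2 with its aryl group; the other serves as the C4–OH protecting group. Insertion sets C3 (S) and gives the cis ring. A Heck reaction adds the stilbene, and acid equilibration at C2 during global debenzylation gives the trans (2S,3S) target.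

Key step: step 5

Remark (assumption): Rh2(S-PTAD)4, dirhodium tetrakis[(S)-(1-adamantyl)(phthalimido)acetate], is assumed to be the catalyst antipode that leads to the (3S) centre; if the sense of induction is the opposite, Rh2(R-PTAD)4 is used with no other change.

**Step 1**
Reactants: 1 1-bromo-3,5-difluorobenzene; 2 3,5-bis(benzyloxy)benzaldehyde
Product: 4 rac-[3,5-bis(benzyloxy)phenyl](4-bromo-2,6-difluorophenyl)methanol, via aryllithium 3 (not isolated)
Conditions: LDA, THF, −78 °C; then 2, −78 °C; H2O
Reagents that add atoms: none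
Why: Directed ortho-lithiation removes the most acidic proton, the one between the two fluorines; the aryllithium is stable at −78 °C and should add 1,2 to the aldehyde, and the carbinol centre is irrelevant because it is oxidized next.

**Step 2**
Reactants: 4 rac-[3,5-bis(benzyloxy)phenyl](4-bromo-2,6-difluorophenyl)methanol
Product: 5 [3,5-bis(benzyloxy)phenyl](4-bromo-2,6-difluorophenyl)methanone
Conditions: Dess–Martin periodinane, CH2Cl2, rt
Reagents that add atoms: none
Why: Dess–Martin oxidation of a secondary diaryl carbinol under neutral conditions should leave the benzyl ethers and aryl halides untouched.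

**Step 3**
Reactants: 5 [3,5-bis(benzyloxy)phenyl](4-bromo-2,6-difluorophenyl)methanone; 6 [4-(benzyloxy)-3-methoxyphenyl]methanol (2.2 equiv)
Product: 9 [3,5-bis(benzyloxy)phenyl](2,6-bis{[4-(benzyloxy)-3-methoxyphenyl]methoxy}-4-bromophenyl)methanone, via sodium alkoxide 7 (not isolated), via monofluoro monoether ketone 8 (not isolated)
Conditions: NaH, THF, 0 °C; then 5, THF–DMF, 0 → 50 °C
Reagents that add atoms: none
Why: Double nucleophilic aromatic substitution (SNAr): both fluorines are ortho to the non-enolizable ketone and fluoride is by far the better leaving group, so the bromide should survive; the second, slower substitution is driven by warming.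

**Step 4**
Reactants: 9 [3,5-bis(benzyloxy)phenyl](2,6-bis{[4-(benzyloxy)-3-methoxyphenyl]methoxy}-4-bromophenyl)methanone
Product: 10 hydrazone of ketone 9
Conditions: N2H4 (anhydrous, excess), N2H4·HCl (cat.), DMSO, 100 °C, argon
Reagents that add atoms: hydrazine, NN
Why: Acid-assisted hydrazone condensation under the forcing conditions used for ortho,ortho'-disubstituted benzophenones; the ortho ethers are not activated enough for displacement, and argon excludes diimide reduction.

**Step 5**
Reactants: 10 hydrazone of ketone 9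
Product: 12 (2R,3S)-3-[3,5-bis(benzyloxy)phenyl]-2-[4-(benzyloxy)-3-methoxyphenyl]-4-{[4-(benzyloxy)-3-methoxyphenyl]methoxy}-6-bromo-2,3-dihydro-1-benzofuran (2,3-cis), via diazo compound 11 (not isolated)
Conditions: MnO2 (activated), CH2Cl2, rt; filter (Celite); Rh2(S-PTAD)4 (1 mol %), CH2Cl2, −20 → 0 °C
Reagents that add atoms: none
Why: MnO2 dehydrogenates the hydrazone to diaryldiazomethane 11, which the dirhodium catalyst turns, with loss of N2, into a donor/donor rhodium carbene whose electrophilic carbon (future C3) takes the benzylic ether hydrogen of one ortho arylmethoxy arm in a hydride-transfer-like, asynchronous insertion and bonds to that carbon (future C2). The closest known reaction type is the enantioselective intramolecular C–H insertion of donor/donor dirhodium carbenes into benzylic ether C–H bonds, which gives 2,3-diaryl-2,3-dihydrobenzofurans. The dihydrofuran ring (O1–C2–C3–C3a–C7a) is closed by C2–C3 bond formation in a 1,5-insertion mode through a five-membered transition state. Both stereocentres arise here: the 2,3-cis relation should follow from the compact transition state in which C–C bond formation outruns bond rotation, and the absolute configuration (3S, with 2R) is imposed by the chiral carboxylate ligands (catalyst control). The step needs site selectivity, secured because the two ortho arms are homotopic and every other benzylic ether C–H is out of reach, and chemoselectivity over azine formation, favoured by the steric shielding of the diazo carbon and the electron-rich, hydride-donating guaiacyl-type CH2. The unused arm remains as the protecting group of the C4 oxygen.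

**Step 6**
Reactants: 12 cis-bromide (2R,3S); 13 1-(benzyloxy)-4-ethenyl-2-methoxybenzene
Product: 14 (2R,3S)-3-[3,5-bis(benzyloxy)phenyl]-2-[4-(benzyloxy)-3-methoxyphenyl]-4-{[4-(benzyloxy)-3-methoxyphenyl]methoxy}-6-{(E)-2-[4-(benzyloxy)-3-methoxyphenyl]ethenyl}-2,3-dihydro-1-benzofuran
Conditions: Pd(OAc)2 (5 mol %), P(o-tol)3, Et3N, DMF, 100 °C
Reagents that add atoms: none
Why: Mizoroki–Heck reaction: zerovalent palladium inserts into the unhindered aryl bromide, syn-carbopalladation at the terminal styrene carbon and syn β-hydride elimination should give the E-stilbene; C2 and C3 are not acidic under these conditions and should be retained.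

**Step 7**
Reactants: 14 cis-stilbene (2R,3S)
Product: 16 bisisorhapontigenin B, 5-[(2S,3S)-4-hydroxy-2-(4-hydroxy-3-methoxyphenyl)-6-[(E)-2-(4-hydroxy-3-methoxyphenyl)ethenyl]-2,3-dihydro-1-benzofuran-3-yl]benzene-1,3-diol, via cis-pentaphenol 15 (not isolated)
Conditions: BCl3 (excess), C6HMe5 (excess), CH2Cl2, −78 °C; then MeOH, −78 °C → rt, hold at rt until cis → trans equilibration is complete
Reagents that add atoms: none
Why: Lewis-acid debenzylation with pentamethylbenzene as a non-basic cation scavenger should cleave the five benzyl ethers and the electron-rich C4 arylmethyl ether while sparing the methyl ethers and the alkene. In the HCl/MeOH formed on quench, the O1–C2 bond of the cis isomer ionizes reversibly to the para-hydroxybenzyl cation (protonated para-quinone methide) and recloses to the thermodynamically favoured trans ring. C3 is not involved, so C2 is set as S by thermodynamic control relative to C3 (S).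

**Compound list**

1 | 1-bromo-3,5-difluorobenzene | Fc1cc(F)cc(Br)c1 | starting material
2 | 3,5-bis(benzyloxy)benzaldehyde | O=Cc1cc(OCc2ccccc2)cc(OCc2ccccc2)c1 | starting material
3 | (4-bromo-2,6-difluorophenyl)lithium | [Li]c1c(F)cc(Br)cc1F | intermediate (not isolated)
4 | rac-[3,5-bis(benzyloxy)phenyl](4-bromo-2,6-difluorophenyl)methanol | OC(c1cc(OCc2ccccc2)cc(OCc2ccccc2)c1)c1c(F)cc(Br)cc1F | intermediate
5 | [3,5-bis(benzyloxy)phenyl](4-bromo-2,6-difluorophenyl)methanone | O=C(c1cc(OCc2ccccc2)cc(OCc2ccccc2)c1)c1c(F)cc(Br)cc1F | intermediate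
6 | [4-(benzyloxy)-3-methoxyphenyl]methanol | COc1cc(CO)ccc1OCc1ccccc1 | starting material
7 | sodium [4-(benzyloxy)-3-methoxyphenyl]methanolate | [Na+].[O-]Cc1ccc(OCc2ccccc2)c(OC)c1 | intermediate (not isolated)
8 | [3,5-bis(benzyloxy)phenyl](2-{[4-(benzyloxy)-3-methoxyphenyl]methoxy}-4-bromo-6-fluorophenyl)methanone | O=C(c1cc(OCc2ccccc2)cc(OCc2ccccc2)c1)c1c(F)cc(Br)cc1OCc1ccc(OCc2ccccc2)c(OC)c1 | intermediate (not isolated)
9 | [3,5-bis(benzyloxy)phenyl](2,6-bis{[4-(benzyloxy)-3-methoxyphenyl]methoxy}-4-bromophenyl)methanone | O=C(c1cc(OCc2ccccc2)cc(OCc2ccccc2)c1)c1c(OCc2ccc(OCc3ccccc3)c(OC)c2)cc(Br)cc1OCc1ccc(OCc2ccccc2)c(OC)c1 | intermediate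
10 | hydrazone of ketone 9 | NN=C(c1cc(OCc2ccccc2)cc(OCc2ccccc2)c1)c1c(OCc2ccc(OCc3ccccc3)c(OC)c2)cc(Br)cc1OCc1ccc(OCc2ccccc2)c(OC)c1 | intermediate
11 | 2-{[3,5-bis(benzyloxy)phenyl](diazo)methyl}-1,3-bis{[4-(benzyloxy)-3-methoxyphenyl]methoxy}-5-bromobenzene | [N-]=[N+]=C(c1cc(OCc2ccccc2)cc(OCc2ccccc2)c1)c1c(OCc2ccc(OCc3ccccc3)c(OC)c2)cc(Br)cc1OCc1ccc(OCc2ccccc2)c(OC)c1 | intermediate (not isolated)
12 | (2R,3S)-3-[3,5-bis(benzyloxy)phenyl]-2-[4-(benzyloxy)-3-methoxyphenyl]-4-{[4-(benzyloxy)-3-methoxyphenyl]methoxy}-6-bromo-2,3-dihydro-1-benzofuran (cis) | Brc1cc(OCc2ccc(OCc3ccccc3)c(OC)c2)c2c(c1)O[C@@H](c1ccc(OCc3ccccc3)c(OC)c1)[C@H]2c1cc(OCc2ccccc2)cc(OCc2ccccc2)c1 | intermediate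
13 | 1-(benzyloxy)-4-ethenyl-2-methoxybenzene (4-benzyloxy-3-methoxystyrene) | C=Cc1ccc(OCc2ccccc2)c(OC)c1 | starting material
14 | (2R,3S)-3-[3,5-bis(benzyloxy)phenyl]-2-[4-(benzyloxy)-3-methoxyphenyl]-4-{[4-(benzyloxy)-3-methoxyphenyl]methoxy}-6-{(E)-2-[4-(benzyloxy)-3-methoxyphenyl]ethenyl}-2,3-dihydro-1-benzofuran (cis) | COc1cc(/C=C/c2cc(OCc3ccc(OCc4ccccc4)c(OC)c3)c3c(c2)O[C@@H](c2ccc(OCc4ccccc4)c(OC)c2)[C@H]3c2cc(OCc3ccccc3)cc(OCc3ccccc3)c2)ccc1OCc1ccccc1 | intermediate
15 | 5-[(2R,3S)-4-hydroxy-2-(4-hydroxy-3-methoxyphenyl)-6-[(E)-2-(4-hydroxy-3-methoxyphenyl)ethenyl]-2,3-dihydro-1-benzofuran-3-yl]benzene-1,3-diol (cis isomer of the target) | COc1cc(/C=C/c2cc(O)c3c(c2)O[C@@H](c2ccc(O)c(OC)c2)[C@H]3c2cc(O)cc(O)c2)ccc1O | intermediate (not isolated)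
16 | bisisorhapontigenin B, 5-[(2S,3S)-4-hydroxy-2-(4-hydroxy-3-methoxyphenyl)-6-[(E)-2-(4-hydroxy-3-methoxyphenyl)ethenyl]-2,3-dihydro-1-benzofuran-3-yl]benzene-1,3-diol | COc1cc(/C=C/c2cc(O)c3c(c2)O[C@H](c2ccc(O)c(OC)c2)[C@H]3c2cc(O)cc(O)c2)ccc1O | target

**Step count.** Total: 7 steps. Longest linear sequence: 7 steps (from 1 to 16).

**Steps most likely to fail**

Step 5. The carbene flanked by two ortho ether arms may insert slowly or with poor facial discrimination, so that azine formation or return to the ketone takes over, or the enantiomeric purity is insufficient. The fallback sets out from ketone 9 and closes the same C2–C3 bond photochemically. Irradiation at 365 nm in degassed benzene should cause δ-hydrogen abstraction from one arylmethoxy CH2 by the excited carbonyl and collapse of the 1,5-biradical (Norrish–Yang-type cyclization). This should give the racemic tertiary alcohol 3-[3,5-bis(benzyloxy)phenyl]-2-[4-(benzyloxy)-3-methoxyphenyl]-4-{[4-(benzyloxy)-3-methoxyphenyl]methoxy}-6-bromo-2,3-dihydro-1-benzofuran-3-ol F1. Ionic deoxygenation (Et3SiH, TFA, CH2Cl2, −40 °C) delivers hydride to the C3 cation anti to the C2 aryl group and should give the racemic 2,3-cis bromide F2. Preparative chromatography on a chiral stationary phase then provides the (2R,3S) enantiomer, which is compound 12, where the fallback rejoins the route.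

Step 4. Hydrazine may fail to add to the carbonyl screened by the two ortho ether arms, or may displace an ortho ether or the bromide on prolonged heating. The fallback sets out from ketone 9. Thionation with Lawesson's reagent (toluene, 100 °C) should give the diaryl thioketone F3. Its C=S group is longer and far more reactive toward nitrogen nucleophiles, and should exchange with N2H4·H2O in THF–EtOH at rt, with loss of H2S, to give hydrazone 10, where the route is rejoined.

Step 7. The ring-opened C2 cation may be captured irreversibly by the arene scavenger or the solvent, the cis-to-trans equilibration may stay incomplete, optical purity may erode by elimination and re-addition at C3, or the acid may oligomerize the electron-rich stilbene. The fallback sets out from bromide 12 and moves the acid-driven events ahead of stilbene formation. TFA with 1,3,5-trimethoxybenzene in CH2Cl2 (0 °C → rt) should remove the acid-labile C4 arylmethyl ether and equilibrate C2, giving (2S,3S)-3-[3,5-bis(benzyloxy)phenyl]-2-[4-(benzyloxy)-3-methoxyphenyl]-6-bromo-2,3-dihydro-1-benzofuran-4-ol F4. A Heck reaction with 13 under the conditions of step 6 should give the trans-stilbene (2S,3S)-3-[3,5-bis(benzyloxy)phenyl]-2-[4-(benzyloxy)-3-methoxyphenyl]-6-{(E)-2-[4-(benzyloxy)-3-methoxyphenyl]ethenyl}-2,3-dihydro-1-benzofuran-4-ol F5. A short BCl3/C6HMe5 debenzylation at −78 °C, with no equilibration stage, then leads to target 16.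

**Further compounds**

F1 | step 5 | rac-3-[3,5-bis(benzyloxy)phenyl]-2-[4-(benzyloxy)-3-methoxyphenyl]-4-{[4-(benzyloxy)-3-methoxyphenyl]methoxy}-6-bromo-2,3-dihydro-1-benzofuran-3-ol (diastereomer mixture) | Brc1cc(OCc2ccc(OCc3ccccc3)c(OC)c2)c2c(c1)OC(c1ccc(OCc3ccccc3)c(OC)c1)C2(O)c1cc(OCc2ccccc2)cc(OCc2ccccc2)c1
F2 | step 5 | racemic 2,3-cis bromide (both enantiomers of 12) | Brc1cc(OCc2ccc(OCc3ccccc3)c(OC)c2)c2c(c1)O[C@@H](c1ccc(OCc3ccccc3)c(OC)c1)[C@H]2c1cc(OCc2ccccc2)cc(OCc2ccccc2)c1.Brc1cc(OCc2ccc(OCc3ccccc3)c(OC)c2)c2c(c1)O[C@H](c1ccc(OCc3ccccc3)c(OC)c1)[C@@H]2c1cc(OCc2ccccc2)cc(OCc2ccccc2)c1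
F3 | step 4 | [3,5-bis(benzyloxy)phenyl](2,6-bis{[4-(benzyloxy)-3-methoxyphenyl]methoxy}-4-bromophenyl)methanethione | S=C(c1cc(OCc2ccccc2)cc(OCc2ccccc2)c1)c1c(OCc2ccc(OCc3ccccc3)c(OC)c2)cc(Br)cc1OCc1ccc(OCc2ccccc2)c(OC)c1
F4 | step 7 | (2S,3S)-3-[3,5-bis(benzyloxy)phenyl]-2-[4-(benzyloxy)-3-methoxyphenyl]-6-bromo-2,3-dihydro-1-benzofuran-4-ol | Brc1cc(O)c2c(c1)O[C@H](c1ccc(OCc3ccccc3)c(OC)c1)[C@H]2c1cc(OCc2ccccc2)cc(OCc2ccccc2)c1
F5 | step 7 | (2S,3S)-3-[3,5-bis(benzyloxy)phenyl]-2-[4-(benzyloxy)-3-methoxyphenyl]-6-{(E)-2-[4-(benzyloxy)-3-methoxyphenyl]ethenyl}-2,3-dihydro-1-benzofuran-4-ol | COc1cc(/C=C/c2cc(O)c3c(c2)O[C@H](c2ccc(OCc4ccccc4)c(OC)c2)[C@H]3c2cc(OCc3ccccc3)cc(OCc3ccccc3)c2)ccc1OCc1ccccc1
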